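The readings were generated by integration for an exercise, and the scatter is random.

At early times free monomer falls at an apparent first-order rate of 0.954 d⁻¹ in Friday's run and 0.418 d⁻¹ in Wednesday's, as read from the first readings, so it falls twice as fast on twice the initiator.

the same everywhere: free monomer 0.50 M
- Friday's: initiator 12 mM; the very flask that is asked about, followed so far
- Wednesday's: initiator 6 mM; run made earlier
- flask: initiator 12 mM; time 6.0 d

| run | time / d | monomer in chains / % | free monomer / % |
|---|---|---|---|
| Friday's | 0.208 | 19 | 82 |
| Friday's | 0.333 | 24 | 77 |
| Friday's | 0.500 | 35 | 63 |
| Friday's | 0.833 | 50 | 50 |
| Friday's | 1.67 | 73 | 29 |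
| Friday's | 2.50 | 80 | 20 |
| Wednesday's | 0.625 | 24 | 77 |
| Wednesday's | 1.25 | 40 | 60 |
| Wednesday's | 2.00 | 54 | 44 |
| Wednesday's | 3.00 | 64 | 34 |
| Wednesday's | 4.00 | 68 | 27 |

(each reading ± 1.5 percentage points)

- average number of monomer units in a chain (chains begun, living or dead) at 6.0 d
- part of the free monomer that has reacted at 6.0 d

- the average divides the monomer in chains by the number of chains begun, living and dead together
- the numbers in the tables scatter by 1.5 percentage points (one standard deviation)
- the earlier runs do not show the number of chains; that part of a forecast is a guess

Two chemists read these runs differently, though both use the charge ratio, 41.7, free monomer charged per initiator charged. Counting reacted free monomer as monomer in chains, the average length is the reacted fraction times this ratio, divided by the share of initiator that begins a chain (the initiator efficiency). With that share fixed, time enters through the reacted fraction.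

A fixed share of any size gives the same doubling. The rates do not part the two chemists. The first chemist assumes that “each initiator starts one chain” and makes the forecast: length 39, with 93% reacted.

The second expects initiator to have another exit. For her, one chain per initiator gives a floor and not an estimate. Her own reckoning, which is not the forecast's, takes Friday's last reading at 2.50 d, where free monomer stands at 20%, and puts that floor at 33.3.

The flask gives a length of 96.9, with 89.3% reacted: the conversion agrees within its margin, while the length is 2.48 times the forecast's.

    free monomer + initiator → living end + monomer in chains (k = 9.40 × 10⁻⁴ L mol⁻¹ s⁻¹)
    initiator → spent initiator A (k = 7.60 × 10⁻⁴ s⁻¹)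
    living end + monomer in chains → dead end B (k = 1.40 × 10⁻⁵ L mol⁻¹ s⁻¹)
    free monomer + living end → monomer in chains + living end, rate k4*[living end]*[free monomer] (k = 0.00220 L mol⁻¹ s⁻¹)

Through the charge ratio, this length means a share of 38.4%, which favours the second chemist. The first chemist's view belongs where the step from initiator to living end far outruns the side loss of initiator. In this flask that step runs at 1.69 h⁻¹ at the charge, slower than the loss at 2.74 h⁻¹. The neighbouring flask has the same charges but is read at 40 h, with 70.8% reacted. One chain per initiator would give it 29.5, and the share of 38.4% gives 76.9. Its simulated length is 77.3.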